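# Target: synthesis proposal by SNAr closure of ring C on a symmetric difluoroarene

## Analysis of the target

The target (19) is a flavone: a benzo ring A fused to a 4-pyranone ring C, with an aryl ring B on C2. Ring A carries a free hydroxyl on C5 (hydrogen-bonded to the C4 carbonyl), a methoxy group on C7 and a 3-methylbut-2-enyl (prenyl) group on C8, and ring B carries a methoxy group on C2' and a free hydroxyl on C4'. There is no stereocentre, and the prenyl double bond bears two identical methyl groups, so no olefin geometry has to be set. The sensitive parts are the trisubstituted olefin (acid, electrophiles, hydrogenation), the two phenols, and C2 of the pyranone, a vinylogous ester carbon that hard nucleophiles can attack. The difficulty is regiochemical: on the phloroglucinol-type ring A the oxygens on C5, C7 and C8a must end as a free phenol, a methyl ether and the ring oxygen, the prenyl group must sit on C8 and not on the very similar C6, and on ring B the 2'- and 4'-oxygens must be told apart. The route rests on the fact that C4a is flanked by two oxygen-bearing carbons, C5 and C8a, while the C7 methoxy group lies para to C4a on the local mirror plane of ring A. A 2,6-dihalo-4-methoxybenzoyl unit therefore has two equivalent halogens, of which either can become C8a while the other becomes C5, ortho to the C4 carbonyl and still open to exchange against oxygen; since C8 is para to C5 and C6 is the only free ortho position, an allyl-type ether on O5 is then the natural carrier for the prenyl group.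

## Retrosynthetic reasoning

**19 to 18.** The last bond cut is the acetal C–O bond of the methoxymethyl ether on O4'. This ether is chosen because it survives the amide base, the carbonate, the alkoxide and the rearrangement, and comes off under mild acid. In 18 the prenyl group is flanked by the ring oxygen and the 7-methoxy group, so it has no free neighbouring hydroxyl that acid could cyclise onto it.

**18 to 15.** The C8–CH2 bond is cut and traced back to an O5–CH2 bond in prenyl ether 15. Direct C-prenylation of a 5,7-dioxygenated flavone would not distinguish C6 from C8. From O5, a first [3,3] shift can only reach C6 (dienone 16), a second [3,3] shift moves the group on to C8 with linear prenyl connectivity (dienone 17), and enolisation releases the 5-hydroxyl of 18. One operation therefore places the prenyl group and frees O5, while O7 stays a methyl ether throughout.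

**15 to 11 and 12.** The C5–O bond is cut. In fluoroflavone 11 the fluorine on C5 is ortho to C4a and thus conjugated to the C4 carbonyl, while the donors on C7 and C8a are meta to it. Substitution by the sodium salt 13 of alcohol 12 (through adduct 14) should therefore be feasible. The gain is that O5 enters already carrying the prenyl group, so no protecting group is ever needed on ring A.

**11 to 8 (key disconnection).** The O1–C8a bond is cut, which opens ring C to diketone 8. The cut is made here and not at O1–C2 because the ring A half of 8 is then a symmetric difluoroarene: closure at either fluorine gives the same flavone, and the fluorine left behind is the handle used above. The forward reaction must make the enolate oxygen on the ring B side of 9 add to a fluorine-bearing carbon (adduct 10) and expel the fluorine.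

**8 to 3 and 5.** The C3–C4 bond is cut between the methyl carbon of ketone 3 (as its enolate 6) and the acyl carbon of acid chloride 5. Ketone 3 has a single enolisable position and 5 has none, so the crossed acylation is unambiguous; the product is held as its salt 7 until work-up.

**3 to 2 to 1, and 5 to 4.** Ketone 3 comes from 1 in two alkylations that use the difference between its two hydroxyls: the free 4-hydroxyl takes the methoxymethyl group (2), and the chelated 2-hydroxyl is then methylated. This sets the 2'-OMe/4'-OH pattern of ring B at the start. Acid chloride 5 is made from acid 4 in one step.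

## Alternatives that were turned down

**Alternative 1:** Ring A is dismantled at C5–C6, C7–C8 and C4a–C5. What remains is diazo ketone A2, a 4-pyranone that already carries ring B and, on the carbon that becomes C8a, a diazoacyl chain bearing the prenyl group, together with methoxyethyne A4 for C6 and C7.
- Forward key step: irradiation of A2 triggers a Wolff rearrangement to ketene A3. A4 adds across the ketene C=C bond with its unsubstituted carbon on the ketene carbonyl carbon, the four-membered ring so formed opens in a four-electron process, and six-electron closure onto the pyranone carbon that becomes C4a, followed by enolisation, gives A1, the 4'-O-allyl ether of 19.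
- For: the mechanism fixes all four ring A substituents of A1, the prenyl group is on carbon from the start, and O5 and O7 differ by origin.
- Against: A2 is a multistep target in itself. Its carbene carbon carries an allylic CH2, so a 1,2-hydrogen shift competes with the Wolff shift. The 2-aryl-4-pyranone chromophore shared by A2 and A1 absorbs light and is photolabile. The closing six-electron step must use a pyranone C=C bond that is part of a vinylogous ester. A4 is volatile and prone to polymerise, and the allyl group of A1 must still be removed.
- Comparison: on certainty of the C8 position this alternative is stronger, since C6 and C8 are never in competition on the way to A1. The chosen route instead offers three purchasable building blocks, polar steps of well-known types and fewer steps overall; it answers the C6/C8 question by a rearrangement in which C6 is only a stopover.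

**Alternative 2:** The C4–C4a bond is cut, with O1–C2 already in place in the (Z)-3-aryl-3-aryloxyacrylic acid A6, whose ring A half already carries the prenyl group and both methyl ethers.
- Forward key step: A6 is converted into acid chloride A7, and a trace of SnCl4 brings about intramolecular Friedel–Crafts acylation at the only free position ortho to the aryloxy oxygen, closing ring C to A5.
- For: the prenyl group blocks one ortho position of the aryloxy ring, so its place on C8 of A5 follows from the constitution of the substrate. The attacked carbon is strongly activated, and a C–C bond is made in the closure.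
- Against: acid chloride formation and a Lewis acid act in the presence of the prenyl olefin, which invites hydrochlorination and cation–olefin chemistry. Only the Z isomer of A6 can close. The ring A half of A6 has to be made by a C-prenylation that is itself unselective. A5 still requires cleavage of the 5-methyl ether alone, next to the 7- and 2'-methyl ethers, with BCl3 or AlCl3, which again threatens the olefin.
- Comparison: this alternative is as strong or stronger on the placement of the prenyl group. The chosen route gives in return an O5 that is never methylated (no selective demethylation), no Lewis acid of that strength in contact with the olefin, and a shorter end game.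

**Alternative 3:** Ring C is cut at C4a–C4, C4–C3 and O1–C2 into iodophenol A9, carbon monoxide A11 and arylacetylene A10.
- Forward key step: PdCl2(PPh3)2, a divalent palladium precatalyst that is reduced in the flask to zerovalent palladium, inserts into the C–I bond of A9 in the presence of a secondary amine. A11 is then taken up, coupling with A10 forms the C4–C3 bond, and the phenol oxygen closes the six-membered ring to A8.
- For: three bonds and a ring in one step, the highest convergence of all the routes, with the prenyl group already on C8 of A8.
- Against: A9 is a pentasubstituted arene whose iodine must be introduced ortho to a free phenol without iodoetherification of the neighbouring prenyl olefin. Its C–I bond is electron-rich and flanked on both sides, so oxidative addition is slow and direct coupling with A10 without uptake of A11 gains ground. Five-membered closure onto the other alkyne carbon competes with the six-membered one. A8 needs the same selective 5-O-demethylation as A5, besides removal of the methoxymethyl group.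
- Comparison: on bonds formed per step this alternative is stronger. The chosen route puts its effort into easily made precursors instead, has its risk in one well-understood closure, and never has to demethylate next to the prenyl group.

Key step: step 5

## Route

Remark: diketone 8 is drawn in the diketo form but is expected to exist largely as its hydrogen-bonded enol. Intermediates 10, 14, 16 and 17 each contain one transient sp3 centre that forms as a racemate and is erased within the same step; 16 and 17 are drawn without the bound europium.

Step 1
Reactants: 1 2,4-dihydroxyacetophenone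
Product: 2 1-[2-hydroxy-4-(methoxymethoxy)phenyl]ethanone
Conditions: MOMCl (1.1 equiv), K2CO3, acetone, 0 °C to rt
Reagents that add atoms: chloromethyl methyl ether, COCCl
Why: Williamson-type O-alkylation; the 2-hydroxyl is held in a hydrogen bond to the acetyl carbonyl and is less acidic and less nucleophilic, so the 4-phenoxide should be alkylated selectively.

Step 2
Reactants: 2 1-[2-hydroxy-4-(methoxymethoxy)phenyl]ethanone
Product: 3 1-[2-methoxy-4-(methoxymethoxy)phenyl]ethanone
Conditions: MeI (2 equiv), K2CO3, DMF, 40 °C
Reagents that add atoms: iodomethane, CI
Why: Williamson ether synthesis; in a dipolar aprotic solvent with excess methylating agent the chelated phenol is alkylated as well, and the acetal is inert to carbonate.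

Step 3
Reactants: 4 2,6-difluoro-4-methoxybenzoic acid
Product: 5 2,6-difluoro-4-methoxybenzoyl chloride
Conditions: (COCl)2 (1.3 equiv), cat. DMF, CH2Cl2, 0 °C to rt; concentrated and used crude
Reagents that add atoms: oxalyl chloride, O=C(Cl)C(Cl)=O
Why: acid chloride formation through the catalytic chloroiminium species; the by-products are gases, so the crude chloride can go directly into the acylation.

Step 4
Reactants: 3 1-[2-methoxy-4-(methoxymethoxy)phenyl]ethanone; 5 2,6-difluoro-4-methoxybenzoyl chloride
Product: 8 1-(2,6-difluoro-4-methoxyphenyl)-3-[2-methoxy-4-(methoxymethoxy)phenyl]propane-1,3-dione, via lithium enolate 6 (not isolated), via lithium diketonate 7 (not isolated)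
Conditions: LiN(SiMe3)2 (2.1 equiv), THF, −78 °C; then 5 (1.0 equiv), −78 to 0 °C; aq NH4Cl
Reagents that add atoms: none
Why: crossed Claisen-type C-acylation of a ketone lithium enolate by an acid chloride; 3 has one enolisable position and 5 none. The second equivalent of base converts the product into salt 7 and so guards it against a second acylation, and the hindered amide should leave the aryl fluorides alone at low temperature.

Step 5
Reactants: 8 1-(2,6-difluoro-4-methoxyphenyl)-3-[2-methoxy-4-(methoxymethoxy)phenyl]propane-1,3-dione
Product: 11 5-fluoro-7-methoxy-2-[2-methoxy-4-(methoxymethoxy)phenyl]chromen-4-one, via potassium enolate 9 (not isolated), via anionic sigma adduct 10 (not isolated)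
Conditions: K2CO3 (2.5 equiv), DMF, 80 °C
Reagents that add atoms: none
Why: K2CO3 turns diketone 8 into potassium enolate 9, and in DMF the potassium chelate is loose enough for rotation about the C3–C4 bond, which places the oxygen on the ring B side over a fluorine-bearing ortho carbon of the benzoyl ring. That oxygen adds to this carbon to give sigma adduct 10, in which the charge rests on the C4 carbonyl oxygen and is helped inductively by the second fluorine; loss of fluoride then restores the arene and gives 11 (addition–elimination, SNAr). The closest known reaction type is the base-mediated cyclisation of 1-(2-haloaryl)-1,3-diketones to flavones. Ring C closes as a six-membered ring by attack of oxygen on an sp2 carbon whose accepting double bond (C8a=C4a, conjugated to C4=O) lies inside the new ring, formally 6-endo-trig, in effect an intramolecular oxa-Michael addition followed by β-elimination of fluoride. No stereocentre is formed, since the sp3 carbon of 10 is transient. The step needs O-attack rather than C-attack of the ambident enolate and a single site on the arene: attack through the central carbon or through the nearer oxygen would demand a four-membered ring, and the two fluorines are related by the mirror plane through C1 and C4 of the benzoyl ring, so both closures give the same flavone. The methoxy group is meta to both fluorine-bearing carbons, so it is not attached to a carbon that carries charge in 10 and acts there only by induction, and K2CO3 is not nucleophilic enough to touch the surviving fluorine of 11.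

Step 6
Reactants: 11 5-fluoro-7-methoxy-2-[2-methoxy-4-(methoxymethoxy)phenyl]chromen-4-one; 12 3-methylbut-2-en-1-ol
Product: 15 7-methoxy-2-[2-methoxy-4-(methoxymethoxy)phenyl]-5-(3-methylbut-2-enyloxy)chromen-4-one, via sodium 3-methylbut-2-en-1-olate 13 (not isolated), via anionic sigma adduct 14 (not isolated)
Conditions: 12 (1.5 equiv), NaH (1.3 equiv), THF, 0 °C; then 11, 0 °C to rt
Reagents that add atoms: none
Why: intermolecular SNAr of a fluorine ortho to an aryl ketone by an alkoxide; alkoxide 13 adds to C5, the charge of adduct 14 is taken up by the C4 carbonyl, and fluoride leaves. The donors on C7 and C8a are meta to C5 and so sit on no charge-bearing carbon of 14, and addition of the alkoxide to C2 is reversible whereas loss of fluoride is not.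

Step 7
Reactants: 15 7-methoxy-2-[2-methoxy-4-(methoxymethoxy)phenyl]-5-(3-methylbut-2-enyloxy)chromen-4-one
Product: 18 5-hydroxy-7-methoxy-2-[2-methoxy-4-(methoxymethoxy)phenyl]-8-(3-methylbut-2-enyl)chromen-4-one, via C6 dienone 16 (not isolated), via C8 dienone 17 (not isolated)
Conditions: Eu(fod)3 (10 mol %; fod = 6,6,7,7,8,8,8-heptafluoro-2,2-dimethyloctane-3,5-dionate), NaHCO3, PhCl, 85 °C
Reagents that add atoms: none
Why: aromatic Claisen rearrangement followed by Cope rearrangement (para-Claisen sequence), as known for 5-O-prenyl flavonoids; the first [3,3] shift can only reach C6, the one free ortho position, and gives dienone 16 with a reversed 1,1-dimethylallyl group, the second [3,3] shift moves it to C8 with linear prenyl connectivity (17), and enolisation gives the chelated phenol 18. Eu(fod)3 binds O5 and the C4 carbonyl and lowers the temperature needed, and NaHCO3 keeps the medium free of acid so that neither the acetal nor the allyl ether is ionised.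

Step 8
Reactants: 18 5-hydroxy-7-methoxy-2-[2-methoxy-4-(methoxymethoxy)phenyl]-8-(3-methylbut-2-enyl)chromen-4-one
Product: 19 5-hydroxy-2-(4-hydroxy-2-methoxyphenyl)-7-methoxy-8-(3-methylbut-2-enyl)chromen-4-one
Conditions: aq HCl (3 M), MeOH, 45 °C
Reagents that add atoms: none
Why: acid-catalysed acetal cleavage; the oxocarbenium fragment is taken up by methanol. The prenyl group on C8 sits between the ring oxygen and the 7-methoxy group, so no free hydroxyl can add to it, and the mild temperature limits Markovnikov addition of solvent to the olefin.

## Compound list

1 | 2,4-dihydroxyacetophenone | CC(=O)c1ccc(O)cc1O | starting material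
2 | 1-[2-hydroxy-4-(methoxymethoxy)phenyl]ethanone | CC(=O)c1ccc(OCOC)cc1O | intermediate
3 | 1-[2-methoxy-4-(methoxymethoxy)phenyl]ethanone | CC(=O)c1ccc(OCOC)cc1OC | intermediate
4 | 2,6-difluoro-4-methoxybenzoic acid | COc1cc(F)c(C(=O)O)c(F)c1 | starting material
5 | 2,6-difluoro-4-methoxybenzoyl chloride | COc1cc(F)c(C(=O)Cl)c(F)c1 | intermediate
6 | lithium 1-[2-methoxy-4-(methoxymethoxy)phenyl]ethenolate (lithium enolate of 3) | [Li+].C=C([O-])c1ccc(OCOC)cc1OC | intermediate (not isolated)
7 | lithium (Z)-3-(2,6-difluoro-4-methoxyphenyl)-1-[2-methoxy-4-(methoxymethoxy)phenyl]-3-oxoprop-1-en-1-olate (lithium salt of 8) | [Li+].COCOc1ccc(/C([O-])=C/C(=O)c2c(F)cc(OC)cc2F)c(OC)c1 | intermediate (not isolated)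
8 | 1-(2,6-difluoro-4-methoxyphenyl)-3-[2-methoxy-4-(methoxymethoxy)phenyl]propane-1,3-dione | COCOc1ccc(C(=O)CC(=O)c2c(F)cc(OC)cc2F)c(OC)c1 | intermediate
9 | potassium (Z)-3-(2,6-difluoro-4-methoxyphenyl)-1-[2-methoxy-4-(methoxymethoxy)phenyl]-3-oxoprop-1-en-1-olate (potassium enolate of 8) | [K+].COCOc1ccc(/C([O-])=C/C(=O)c2c(F)cc(OC)cc2F)c(OC)c1 | intermediate (not isolated)
10 | potassium 5,8a-difluoro-7-methoxy-2-[2-methoxy-4-(methoxymethoxy)phenyl]-8aH-chromen-4-olate (sigma adduct, C8a racemic) | [K+].COCOc1ccc(C2=CC([O-])=C3C(F)=CC(OC)=CC3(F)O2)c(OC)c1 | intermediate (not isolated)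
11 | 5-fluoro-7-methoxy-2-[2-methoxy-4-(methoxymethoxy)phenyl]chromen-4-one | COCOc1ccc(-c2cc(=O)c3c(F)cc(OC)cc3o2)c(OC)c1 | intermediate
12 | 3-methylbut-2-en-1-ol | CC(C)=CCO | starting material
13 | sodium 3-methylbut-2-en-1-olate | [Na+].CC(C)=CC[O-] | intermediate (not isolated)
14 | sodium 5-fluoro-7-methoxy-2-[2-methoxy-4-(methoxymethoxy)phenyl]-5-(3-methylbut-2-enyloxy)-5H-chromen-4-olate (sigma adduct, C5 racemic) | [Na+].COCOc1ccc(C2=CC([O-])=C3C(=CC(OC)=CC3(F)OCC=C(C)C)O2)c(OC)c1 | intermediate (not isolated)
15 | 7-methoxy-2-[2-methoxy-4-(methoxymethoxy)phenyl]-5-(3-methylbut-2-enyloxy)chromen-4-one | COCOc1ccc(-c2cc(=O)c3c(OCC=C(C)C)cc(OC)cc3o2)c(OC)c1 | intermediate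
16 | 7-methoxy-2-[2-methoxy-4-(methoxymethoxy)phenyl]-6-(2-methylbut-3-en-2-yl)-6H-chromene-4,5-dione (C6 racemic) | COCOc1ccc(C2=CC(=O)C3=C(O2)C=C(OC)C(C(C)(C)C=C)C3=O)c(OC)c1 | intermediate (not isolated)
17 | 7-methoxy-2-[2-methoxy-4-(methoxymethoxy)phenyl]-8-(3-methylbut-2-enyl)-8H-chromene-4,5-dione (C8 racemic) | COCOc1ccc(C2=CC(=O)C3=C(O2)C(CC=C(C)C)C(OC)=CC3=O)c(OC)c1 | intermediate (not isolated)
18 | 5-hydroxy-7-methoxy-2-[2-methoxy-4-(methoxymethoxy)phenyl]-8-(3-methylbut-2-enyl)chromen-4-one | COCOc1ccc(-c2cc(=O)c3c(O)cc(OC)c(CC=C(C)C)c3o2)c(OC)c1 | intermediate
19 | 5-hydroxy-2-(4-hydroxy-2-methoxyphenyl)-7-methoxy-8-(3-methylbut-2-enyl)chromen-4-one | COc1cc(O)ccc1-c1cc(=O)c2c(O)cc(OC)c(CC=C(C)C)c2o1 | target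

## Step count and least certain steps

Total: 8 steps. Longest linear sequence: 7 steps (steps 1, 2, 4, 5, 6, 7 and 8, from 1); step 3 prepares the second partner for step 4.

**Step 5 (key step).** The most likely trouble is cleavage of the 1,3-diketone by a retro-Claisen process (hydroxide from wet carbonate, or dimethylamine from the solvent on long heating), together with intermolecular substitution of the fluorine that survives in 11. Slow closure of the chelated diketonate is the lesser risk. The fallback sets out from 8 and avoids base and amine altogether. Compound 8 is silylated (Me3SiCl, Et3N, CH2Cl2) to the enol silyl ether (Z)-1-(2,6-difluoro-4-methoxyphenyl)-3-[2-methoxy-4-(methoxymethoxy)phenyl]-3-(trimethylsilyloxy)prop-2-en-1-one F1; the silyl group shuttles between the two oxygens, so its initial position does not matter. A catalytic amount of CsF in MeCN then removes silicon and frees a non-chelated enolate, which closes onto the arene. The fluoride it expels carries the chain on and ends on silicon. This fluoride-triggered substitution of silyl ethers on activated aryl fluorides is a known reaction type, and the fallback returns to the route at 11.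

**Step 6.** The alkoxide may add to C2 of the pyranone, open ring C and fragment the resulting diketone, in competition with substitution at C5; the C4 carbonyl is only a vinylogous ester and activates C5 moderately. The fallback places the prenyl ether before any pyranone exists. It sets out from 5, which is treated with two equivalents of alkoxide 13 (THF, 0 °C to rt). The first equivalent makes the ester and the second displaces one of the two equivalent fluorines, giving 3-methylbut-2-enyl 2-fluoro-4-methoxy-6-(3-methylbut-2-enyloxy)benzoate F2; the new ether deactivates the ring against a second substitution, and ester exchange is degenerate. Claisen condensation of F2 with enolate 6 (from 3, LiN(SiMe3)2, THF, −78 °C to rt) gives 1-[2-fluoro-4-methoxy-6-(3-methylbut-2-enyloxy)phenyl]-3-[2-methoxy-4-(methoxymethoxy)phenyl]propane-1,3-dione F3. F3 is closed as in step 5 but at higher temperature (K2CO3, DMSO, 100 °C), because the single remaining fluorine is less activated. The fallback returns to the route at 15.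

**Step 7.** The sequence may stop after the first shift, when enolisation of dienone 16 to a 6-(1,1-dimethylallyl) phenol outruns the second shift. The Lewis acid may also ionise the allyl–oxygen bond, which leads to loss of the prenyl group or to a 1,3-shift to C6. The fallback makes the C8–C bond by cross-coupling and sets out from 11. Electrophilic iodination (N-iodosuccinimide, cat. CF3CO2H, MeCN, 0 °C) is expected at C8, which is ortho to both ring A oxygens and para to fluorine, to give 5-fluoro-8-iodo-7-methoxy-2-[2-methoxy-4-(methoxymethoxy)phenyl]chromen-4-one F4; competing iodination of the electron-rich ring B is the weak point of this fallback. Stille coupling with tributyl(3-methylbut-2-enyl)stannane (Pd(PPh3)4, DMF, 80 °C) then gives 5-fluoro-7-methoxy-2-[2-methoxy-4-(methoxymethoxy)phenyl]-8-(3-methylbut-2-enyl)chromen-4-one F5, where coupling through the far end of the allyl unit is the risk. The fluorine is finally exchanged for hydroxyl with 2-(methylsulfonyl)ethanol and NaH in DMF. The ether 7-methoxy-2-[2-methoxy-4-(methoxymethoxy)phenyl]-5-[2-(methylsulfonyl)ethoxy]-8-(3-methylbut-2-enyl)chromen-4-one F6 is not isolated; it loses methyl vinyl sulfone under the basic conditions, and the fallback returns to the route at 18.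

**Step 4.** O-acylation of the enolate to an enol ester, a second acylation, or attack of the amide base on the acid chloride may lower the efficiency. The fallback changes both the acyl donor and the mode of enolisation and sets out from 5. With benzotriazole and Et3N in CH2Cl2, 5 gives 1-(2,6-difluoro-4-methoxybenzoyl)benzotriazole F7. Ketone 3 is then enolised under soft conditions (MgBr2·OEt2, i-Pr2NEt, CH2Cl2, rt) and C-acylated by F7; the product is held as a magnesium chelate until acidic work-up. The fallback returns to the route at 8.

## Further compounds

F1 | step 5 | (Z)-1-(2,6-difluoro-4-methoxyphenyl)-3-[2-methoxy-4-(methoxymethoxy)phenyl]-3-(trimethylsilyloxy)prop-2-en-1-one | COCOc1ccc(/C(O[Si](C)(C)C)=C/C(=O)c2c(F)cc(OC)cc2F)c(OC)c1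
F2 | step 6 | 3-methylbut-2-enyl 2-fluoro-4-methoxy-6-(3-methylbut-2-enyloxy)benzoate | COc1cc(F)c(C(=O)OCC=C(C)C)c(OCC=C(C)C)c1
F3 | step 6 | 1-[2-fluoro-4-methoxy-6-(3-methylbut-2-enyloxy)phenyl]-3-[2-methoxy-4-(methoxymethoxy)phenyl]propane-1,3-dione | COCOc1ccc(C(=O)CC(=O)c2c(F)cc(OC)cc2OCC=C(C)C)c(OC)c1
F4 | step 7 | 5-fluoro-8-iodo-7-methoxy-2-[2-methoxy-4-(methoxymethoxy)phenyl]chromen-4-one | COCOc1ccc(-c2cc(=O)c3c(F)cc(OC)c(I)c3o2)c(OC)c1
F5 | step 7 | 5-fluoro-7-methoxy-2-[2-methoxy-4-(methoxymethoxy)phenyl]-8-(3-methylbut-2-enyl)chromen-4-one | COCOc1ccc(-c2cc(=O)c3c(F)cc(OC)c(CC=C(C)C)c3o2)c(OC)c1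
F6 | step 7 | 7-methoxy-2-[2-methoxy-4-(methoxymethoxy)phenyl]-5-[2-(methylsulfonyl)ethoxy]-8-(3-methylbut-2-enyl)chromen-4-one | COCOc1ccc(-c2cc(=O)c3c(OCCS(C)(=O)=O)cc(OC)c(CC=C(C)C)c3o2)c(OC)c1
F7 | step 4 | 1-(2,6-difluoro-4-methoxybenzoyl)benzotriazole | COc1cc(F)c(C(=O)n2nnc3ccccc32)c(F)c1
A1 | alternative 1 | 5-hydroxy-7-methoxy-2-[2-methoxy-4-(prop-2-enyloxy)phenyl]-8-(3-methylbut-2-enyl)chromen-4-one | C=CCOc1ccc(-c2cc(=O)c3c(O)cc(OC)c(CC=C(C)C)c3o2)c(OC)c1
A2 | alternative 1 | 2-diazo-1-{6-[2-methoxy-4-(prop-2-enyloxy)phenyl]-4-oxo-4H-pyran-2-yl}-5-methylhex-4-en-1-one | C=CCOc1ccc(-c2cc(=O)cc(C(=O)C(=[N+]=[N-])CC=C(C)C)o2)c(OC)c1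
A3 | alternative 1 | 2-{6-[2-methoxy-4-(prop-2-enyloxy)phenyl]-4-oxo-4H-pyran-2-yl}-5-methylhexa-1,4-dien-1-one (ketene) | C=CCOc1ccc(-c2cc(=O)cc(C(CC=C(C)C)=C=O)o2)c(OC)c1
A4 | alternative 1 | methoxyethyne | COC#C
A5 | alternative 2 | 5,7-dimethoxy-2-[2-methoxy-4-(propan-2-yloxy)phenyl]-8-(3-methylbut-2-enyl)chromen-4-one | COc1cc(OC(C)C)ccc1-c1cc(=O)c2c(OC)cc(OC)c(CC=C(C)C)c2o1
A6 | alternative 2 | (Z)-3-[3,5-dimethoxy-2-(3-methylbut-2-enyl)phenoxy]-3-[2-methoxy-4-(propan-2-yloxy)phenyl]prop-2-enoic acid | COc1cc(OC(C)C)ccc1/C(Oc1cc(OC)cc(OC)c1CC=C(C)C)=C/C(=O)O
A7 | alternative 2 | (Z)-3-[3,5-dimethoxy-2-(3-methylbut-2-enyl)phenoxy]-3-[2-methoxy-4-(propan-2-yloxy)phenyl]prop-2-enoyl chloride | COc1cc(OC(C)C)ccc1/C(Oc1cc(OC)cc(OC)c1CC=C(C)C)=C/C(=O)Cl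
A8 | alternative 3 | 5,7-dimethoxy-2-[2-methoxy-4-(methoxymethoxy)phenyl]-8-(3-methylbut-2-enyl)chromen-4-one | COCOc1ccc(-c2cc(=O)c3c(OC)cc(OC)c(CC=C(C)C)c3o2)c(OC)c1
A9 | alternative 3 | 2-iodo-3,5-dimethoxy-6-(3-methylbut-2-enyl)phenol | COc1cc(OC)c(CC=C(C)C)c(O)c1I
A10 | alternative 3 | 1-ethynyl-2-methoxy-4-(methoxymethoxy)benzene | COCOc1ccc(C#C)c(OC)c1
A11 | alternative 3 | carbon monoxide | [C-]#[O+]
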